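Set the constants side by side and this flask becomes a contest for the partner: a chain step against a first-order decomposition.

    initiator → 2 initiating radical (k1 = 0.00101 s⁻¹)
    starting material + initiating radical → chain carrier (k2 = 12500 L mol⁻¹ s⁻¹)
    partner + chain carrier → target + initiating radical (k3 = 2.69 × 10⁵ L mol⁻¹ s⁻¹)
    2 chain carrier → ended chains (k4 = 8 × 10⁸ L mol⁻¹ s⁻¹)
    partner + target → over-reaction product (k5 = 0.00452 L mol⁻¹ s⁻¹)
    partner → decomposed reagent (k6 = 0.0128 s⁻¹)

starting material 0.95 M; partner 0.950 M; initiator 9.5 mM; time 4.0 h

- percentages count the starting material that a species holds: one ended chains counts as two
- a step written with two of one species runs at k times the square of its concentration and takes two of it each time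
- the reaction counts as stopped when no species that holds the starting material changes by six tenths of a point or more over the second half of the time
- run time (flask): 4.0 h

1. the state of affairs at 4.0 h: stopped, and by what, or still going (forward and back rates have come level / all of the starting material has reacted / the partner has run out first / it is still moving)
2. part of the starting material gone at 4.0 h
3. the target standing at 4.0 h, as a percentage of the starting material charged
4. the over-reaction product standing at 4.0 h, as a percentage of the starting material charged

I keep the ledger on the partner. Radicals are born in pairs from the initiator and die in pairs as chain carrier, so equating the two rates puts the chain carrier at the square root of the initiator's decay constant times the initiator over the termination constant, 1.10 × 10⁻⁷ M. At that level the chain step takes partner at 0.0295 s⁻¹ and decomposition at 0.0128 s⁻¹. Work with the fraction of partner left: it decays with the sum of these, 0.0423 s⁻¹, falling by a factor of e every 23.7 s. That is far shorter than the initiator's half-life, so I hold the level fixed in this reckoning.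

The first entry is the chain share, the chain step's rate over the sum of the two, 69.7%, which books 0.662 M of partner into target. The second entry, decomposition, takes 0.288 M. The third is a withdrawal from target: over-reaction, integrated as the fraction left falls from full to empty, comes to half of 0.00452 L mol⁻¹ s⁻¹ times the share times the charge squared over the summed constant, 0.0336 M. This entry draws the same amount of partner as well, which the first two entries do not allow for, so my ledger overruns the charge by that amount.

The books close on the partner, the limiting reagent, because chain turnover plus the ended chains asks less than the starting material charged. I commit to conversion 71.7%, target 66.2% and over-reaction product 3.54%.

The forecast says the partner has run out first, with conversion 69.2%, target 64% and over-reaction product 3.2%, on the ground that “The partner is gone within a few minutes, while the initiator has barely decayed.” Its conversion and target stand below mine.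

The flask gives the partner has run out first, with 0% of the partner left, conversion 69.2%, target 63.9% and over-reaction product 3.23%. In this flask the chain step and decomposition ran together at the start, with target at 63.9% and over-reaction product at 3.23% by 0.200 h. Afterwards the remaining initiator fed ended chains, from 1.53% at 0.400 h to 2.00% at 2.00 h. Read back from the partner charged, less the 0.281 M of decomposed reagent and the partner held in over-reaction product, the chain share comes to 67.2%, against 69.7% reckoned.

In the neighbour flask with 0.38 M of partner, the chain carrier level contains no partner, so the same share gives conversion 29.9%, target 27.3% and over-reaction product 0.567%. That neighbour computes to 29.4%, 26.8% and 0.549%.

The numbers are assumed; no experiment stands behind them.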